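The share of its charge turned into target at the last reading is 87.5% in the ash run and 87.9% in the oak run, which is alike although the oak run was charged with half the starting material at the same free catalyst, so at that catalyst charge these two runs behave as first order in starting material. I therefore reckon with the logarithmic conversion L = ln(S/(S − P)), where S is the starting material charged and P the target at time t.

| flask | starting material | free catalyst | time |
|---|---|---|---|
| ash | 0.600 M | 0.0180 M |  |
| oak | 0.300 M | 0.0180 M |  |
| cedar | 0.600 M | 0.0540 M |  |
| larch | 1.80 M | 0.00590 M | 110 h |

- ash run (time / h: [target] / M): 3.9: 0.0848; 12: 0.1906; 23: 0.2670; 36: 0.3332; 52: 0.4003; 69: 0.4484; 89: 0.4910; 110: 0.5252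
- oak run (time / h: [target] / M): 3.9: 0.0461; 12: 0.0955; 23: 0.1304; 36: 0.1636; 52: 0.1974; 69: 0.2262; 89: 0.2458; 110: 0.2637
- cedar run (time / h: [target] / M): 3.9: 0.1411; 12: 0.2969; 23: 0.3763; 36: 0.4221; 52: 0.4648; 69: 0.4991; 89: 0.5281; 110: 0.5498

(scatter of a reading: 0.002 M)

- Overall: starting material -> target, with free catalyst as catalyst.
- Constant volume, constant temperature.
- An order is taken over about fifteen percent of the charge, up and down.

- apparent order in [free catalyst] of the starting rate, round the charge of the ash run (the rate where two percent of its starting material have turned into target)
- apparent order in [starting material] of the starting rate, round the charge of the ash run (the rate where two percent of its starting material have turned into target) (one fixed amount of target, the same in the runs compared)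
- the oak run starts with 0.300 M less of starting material than the ash run, and with no target. Compared where both hold the same amount of starting material, once fifteen percent of what the oak run was charged with has turned into target, is the oak run faster, slower or alike (within a tenth)?
- target in the larch run at 110 h, as a share of the starting material charged

The neighbour I compare is the cedar run, which has the starting material of the ash run and 3.00 times its free catalyst. The cedar run ends higher than the ash run, but the gap in L between them reads 0.405 at 36 h and 0.399 at 110 h. As far as the scatter shows, then, the catalyst has paid a fixed sum by the earlier time, and both runs climb on one slope afterwards. So at late times I write L = k t + b C, with C the free catalyst charged, k the background rate constant, and b the burst per unit of catalyst charged. Both constants come from the last readings: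

L (ash) = 2.08, L (cedar) = 2.48

b = (L cedar − L ash) / (C cedar − C ash) = 11.1 M⁻¹

k = (L ash − b C ash) / t = 0.0171 h⁻¹

The larch run has a larger charge of starting material than the ash run, which I take not to move the share, as the step from the oak run to the ash run did not, and a smaller charge of free catalyst, so its burst weighs far less than its background:

L (larch) = k t + b C = 1.88 + 0.0654 = 1.95

The fraction left is exp(−L), so I expect target at 85.7% of the larch charge.

The forecast gives order 0.45 in free catalyst, order 1 in starting material, the oak run faster, and 85.7% for the larch run, on the ground that "The burst is proportional to catalyst charge and independent of starting material".

The flask gives orders 0.45 and 1.0, the oak run faster by a factor of 2.1, and the larch run at 85.5%.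

    2 free catalyst ⇌ catalyst dimer, settled at all times (36.50 M⁻¹)
    free catalyst + starting material → target + free catalyst (2.754 M⁻¹ h⁻¹)
    starting material → target (0.01696 h⁻¹)
    free catalyst → spent catalyst (0.2419 h⁻¹)

The larch run ends where it ends because of the conversion of starting material into target without catalyst: its catalyst charge buys a b C of 0.0654 against 1.88 for k t. With that conversion taken away, the larch run keeps L = b C, which is 6.33% of its charge as target, and the larch run made without that conversion stands at 6.50%.

(The earlier runs and the new flask stem from a simulated flask for an exercise.)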